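All runs stem from a simulated flask from invented constants, noise included.

At early times in the midnight flask, substrate falls faster than target rises: at 6.00 h substrate reads 49.0% and target 32.6%, so part of the substrate gone does not show as target.

| flask | substrate | coupling partner | temperature | remark | time |
|---|---|---|---|---|---|
| midnight | 0.50 M | 1.05 equiv | 25 °C | the very flask that is asked about, followed so far |  |
| summer | 0.50 M | 1.05 equiv | 31 °C | run made earlier |  |
| flask | 0.50 M | 1.05 equiv | 25 °C |  | 3.0 d |

| run | time / h | target / % | substrate / % |
|---|---|---|---|
| midnight | 6.00 | 32.6 | 49.0 |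
| midnight | 10.0 | 46.1 | 29.2 |
| midnight | 15.0 | 55.6 | 16.4 |
| midnight | 25.0 | 65.5 | 5.4 |
| midnight | 40.0 | 68.9 | 1.3 |
| midnight | 72.0 | 69.4 | 0.4 |
| summer | 6.00 | 58.6 | 19.3 |
| summer | 10.0 | 65.2 | 4.6 |
| summer | 15.0 | 71.6 | 3.8 |
| summer | 25.0 | 72.6 | 0.5 |
| summer | 40.0 | 73.7 | 0.2 |
| summer | 72.0 | 74.7 | 2.6 |

(each reading ± 1 percentage point)

- teal: at 3.0 d add coupling partner, 100% of the amount charged, then wait 6.0 d
- blue: at 3.0 d take out 90% of the target then present, then wait 6.0 d
- violet: change nothing and wait 6.0 d more
- grey: at 3.0 d raise the temperature by 25 K, then wait 6.0 d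

- target, in percent of the substrate first charged, at 3.0 d
- the option that brings most further target ("none" if no option brings more than 2 percentage points) (teal / blue / violet / grey / none)
- target present, with what was taken out counted in, in percent of the substrate first charged, after blue
- target present, with what was taken out counted in, in percent of the substrate first charged, after grey

- what is taken out of target is counted as made
- the numbers in the tables scatter with a standard deviation of 1 percentage point
- additions bring no volume worth counting

I fold the midnight readings at 72.0 h into one number: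

φ = target / substrate spent = 0.697

This φ, the yield per turn, is the target found per unit of substrate spent. It is a reading and carries the scatter. The partner stands at 1.05 equiv, more than one per substrate, so I apply φ to the substrate and expect about 69.4% at 3.0 d. The substrate still there, 0.4%, is worth this much at φ:

φ × substrate left = 0.28 percentage points

So I expect little from teal or violet.

Is one number enough? The summer flask has the same charge but runs warmer, and its reading at 40.0 h gives:

φ = 0.738

That is higher than in the midnight flask. So φ moves with temperature, and it does not say whether the missing part is lost or held back. For me, blue and grey stay open.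

The forecast gives 69.6% now, none as best, 69.8% after blue and 70% after grey, holding that “the stall comes from lost substrate, not from equilibrium or a shortage of partner”.

    intermediate C → side product B (k = 0.0520 h⁻¹, Ea = 106 kJ mol⁻¹)
    substrate → intermediate A (k = 0.100 h⁻¹, Ea = 102 kJ mol⁻¹)
    coupling partner + intermediate A → target (k = 5.20 M⁻¹ h⁻¹, Ea = 56.0 kJ mol⁻¹)
    coupling partner + intermediate B → intermediate C (k = 0.550 M⁻¹ h⁻¹, Ea = 60.0 kJ mol⁻¹)
    coupling partner + intermediate B → side product A (k = 0.370 M⁻¹ h⁻¹, Ea = 69.0 kJ mol⁻¹)
    substrate ⇌ intermediate B (K = 1.50, k = 0.0230 h⁻¹, Ea = 112 kJ mol⁻¹, ΔH = −21.0 kJ mol⁻¹)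
    target ⇌ isomer of the product (K = 0.200, k = 0.610 h⁻¹, Ea = 82.0 kJ mol⁻¹, ΔH = −87.0 kJ mol⁻¹)
    (constants at 25 °C)

The flask gives 69.0% at 3.0 d, and the best option is grey: grey adds 13 points, reaching 82.2%, while blue adds 11 points, reaching 79.6%. In the neighbouring flask, charged with 0.630 equiv, the partner is the limiting reagent, with 0% left at 3.0 d. Taking φ on that charge, I reckon 43.9% of target. That neighbouring flask gives 47.1%, with intermediate A at 30.7%.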